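All constants are assumed; no experiment stands behind them.

One J at the charged [L] grows at 14.6 h⁻¹, counted in units of L. This growth speed, k2 times [L], is the pseudo-first-order constant of a single chain, and I carry it through this flask.

L 2.5 M; X 250 mM; time 6.0 h

    L + G → L.G (k1 = 0.00345 M⁻¹ min⁻¹)
    L + J → Q + J, rate k2*[J]*[L] (k2 = 0.0974 M⁻¹ min⁻¹)
    L + G → J + Q (k3 = 0.00206 M⁻¹ min⁻¹)
    X → G (k4 = 0.00112 min⁻¹)

- the average divides the monomer in chains by the number of chains begun, living and dead together
- run time (flask): 6.0 h

1. whether the average number of monomer units in a chain (chains begun, living or dead) reaches 30 by 6.0 h (no / yes)
2. average number of monomer units in a chain (chains begun, living or dead) at 6.0 h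

No step in the scheme removes J, and L.G carries no Q, so I count J as the chains begun. Step 3 gives each chain its first unit. While [L] stays as charged, the average length is therefore one plus the growth speed times the mean age of the chains. How many chains are begun drops out, so I need their age, and two extreme flasks give it in the head.

If G stood at a steady level from the first moment, J would be born evenly and the mean age would be half of the run:

1 + 14.6 h⁻¹ × 6.0 h / 2 = 44.8

If G were still building up, births would rise in proportion to time and the mean age would be a third of the run:

1 + 14.6 h⁻¹ × 6.0 h / 3 = 30.2

G approaches its level on its own time, 1.21 h. The real flask starts like the second case and then turns towards the first, so I put its mean age between the two, because this time is shorter than the run. The falling [L] pulls the length down by an amount I leave open, so I commit to a narrow yes and to a length between 30.2 and 44.8, not a single number.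

The forecast says yes and gives 34, a single number inside my range, adding that “the ratio rises past 30 at around 5 to 5.5 h”.

The flask gives yes and 33.7 at 6.0 h. It reaches the wanted length at 5.20 h, with 26.3% of the L reacted, so this flask clears the mark with 0.800 h of the run left. Taken at the growth speed of the charged [L], its length corresponds to an apparent mean age of 2.24 h, which is 0.373 of the run. At 0.600 h, earlier than the approach time of G, the rising-birth case gives 3.92, and the flask stands at 4.05.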